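**Strategy.** The target is cut at the pyrrole N–CH2 bond into a 3,4-bis(7,8-dioxygenated quinolin-5-yl)pyrrole and (S)-1-(3-chloropropyl)-3-methylazecane. The plan rests on building both pyridine rings onto a preformed diarylpyrrole. In each quinoline, C4a is the only hydrogen-bearing carbon ortho to the nitrogen-bearing C8a (C8 carries oxygen) and lies para to the C7 oxygen, so acrolein can span N1 and C4a. One twofold Skraup annulation thus forms N1–C2 and C4–C4a on both arms (four bonds, two rings) from 3,4-bis(3-amino-4,5-dimethoxyphenyl)-1-tosylpyrrole, which comes from a double Suzuki coupling and nitro reduction.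

Key step: step 8

Assumption: the target carries no axial descriptors, so the two quinolinyl–pyrrole axes are treated as freely rotating and C3 of the azecane, (S), is the only stereogenic element.

Remark: the azecane stereocentre is taken from (R)-3-bromo-2-methylpropan-1-ol. Chain extension at its bromomethyl carbon changes the descriptor to S through the priority rules only, and no later step makes or breaks a bond at C3 or places a carbonyl next to it. The ten-membered ring is closed by sulfonamide N-alkylation.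

**Route**

Step 1
Reactants: 1 4-bromo-2-methoxyphenol
Product: 2 4-bromo-2-methoxy-6-nitrophenol
Conditions: HNO3 (65%, 1.05 equiv), AcOH, 10 °C
Reagents that add atoms: nitric acid, O[N+](=O)[O-]
Why: Electrophilic aromatic nitration directed by the free phenol, whose para position is blocked by bromine, so the nitro group should enter the one open ortho carbon (C6).

Step 2
Reactants: 2 4-bromo-2-methoxy-6-nitrophenol
Product: 3 5-bromo-1,2-dimethoxy-3-nitrobenzene
Conditions: MeI, K2CO3, DMF, 50 °C
Reagents that add atoms: iodomethane, CI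
Why: Williamson O-methylation, in which the acidic ortho-nitrophenoxide attacks iodomethane by SN2.

Step 3
Reactants: 3 5-bromo-1,2-dimethoxy-3-nitrobenzene
Product: 4 2-(3,4-dimethoxy-5-nitrophenyl)-4,4,5,5-tetramethyl-1,3,2-dioxaborolane
Conditions: B2pin2, Pd(dppf)Cl2 (3 mol%), KOAc, 1,4-dioxane, 90 °C
Reagents that add atoms: bis(pinacolato)diboron, CC1(C)OB(OC1(C)C)B1OC(C)(C)C(C)(C)O1
Why: Miyaura borylation, favoured by the electron-poor C–Br bond, with nitro and ether groups inert to the acetate-mediated boron transfer.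

Step 4
Reactants: 5 1-(triisopropylsilyl)pyrrole
Product: 6 3,4-dibromo-1-(triisopropylsilyl)pyrrole
Conditions: NBS (2.0 equiv), THF, −78 °C to rt
Reagents that add atoms: N-bromosuccinimide, O=C1CCC(=O)N1Br
Why: Electrophilic bromination in which the bulky N-silyl group shields C2 and C5, so both bromines should enter the β-carbons C3 and C4.

Step 5
Reactants: 6 3,4-dibromo-1-(triisopropylsilyl)pyrrole
Product: 8 3,4-dibromo-1-tosylpyrrole, via 3,4-dibromo-1H-pyrrole 7 (not isolated)
Conditions: TBAF, THF, 0 °C; aqueous wash, dried solution used at once; NaH, TsCl, THF, 0 °C to rt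
Reagents that add atoms: 4-toluenesulfonyl chloride, Cc1ccc(cc1)S(Cl)(=O)=O
Why: Fluoride-induced N-desilylation followed by N-sulfonylation of the sodium pyrrolide, telescoped because the free dibromopyrrole does not keep on concentration.

Step 6
Reactants: 8 3,4-dibromo-1-tosylpyrrole; 4 2-(3,4-dimethoxy-5-nitrophenyl)-4,4,5,5-tetramethyl-1,3,2-dioxaborolane (2.4 equiv)
Product: 9 3,4-bis(3,4-dimethoxy-5-nitrophenyl)-1-tosylpyrrole
Conditions: Pd(PPh3)4 (8 mol%), Na2CO3 (2 M aq), DME, 85 °C
Reagents that add atoms: none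
Why: Twofold Suzuki–Miyaura coupling, in which the N-sulfonyl group activates both C–Br bonds toward oxidative addition and the boronate carries no ortho substituent.

Step 7
Reactants: 9 3,4-bis(3,4-dimethoxy-5-nitrophenyl)-1-tosylpyrrole
Product: 10 3,4-bis(3-amino-4,5-dimethoxyphenyl)-1-tosylpyrrole
Conditions: H2 (1 atm), 10% Pd/C, EtOAc/EtOH, rt
Reagents that add atoms: none
Why: Catalytic hydrogenation of both aryl nitro groups to anilines, which should leave the sulfonamide, the aryl ethers and the pyrrole untouched since no carbon–halogen bond remains.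

Step 8
Reactants: 10 3,4-bis(3-amino-4,5-dimethoxyphenyl)-1-tosylpyrrole; 11 acrolein (6 equiv)
Product: 13 3,4-bis(7,8-dimethoxyquinolin-5-yl)-1-tosylpyrrole, via bis(1,2-dihydroquinoline) 12 (not isolated)
Conditions: 11 (slow addition), p-chloranil (2.2 equiv), conc. HCl, n-BuOH, 100 °C
Reagents that add atoms: none
Why: Each aniline nitrogen adds in conjugate fashion to protonated acrolein (N1–C2), the pendant aldehyde, activated by protonation or as its anil, is attacked by ring carbon C4a in an intramolecular Friedel–Crafts hydroxyalkylation (C4–C4a), water is lost to give the bis(1,2-dihydroquinoline) 12, and p-chloranil then takes two hydrogens from each new ring. This is the Skraup–Doebner–von Miller quinoline synthesis, long used to turn 2-alkoxyanilines into 8-alkoxyquinolines and diamines into doubly annulated products, applied here to a new bis-aniline. Each of the two pyridine rings closes in a 6-exo-trig mode at the carbonyl carbon, the C=O bond lying outside the new ring while the aromatic C4a–C8a bond lies inside it. No stereocentre is created, and the quinolinyl–pyrrole axes are not defined stereo-elements of the target. The step needs regioselectivity, which the substrate enforces because C8 already bears a methoxy group, leaving C4a as the only hydrogen-bearing carbon ortho to nitrogen, further activated by the para methoxy group at C7. It also needs chemoselectivity for the anilines over the pyrrole α-carbons, which the electron-withdrawing N-sulfonyl group should provide, helped by slow addition that keeps free acrolein low.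

Step 9
Reactants: 13 3,4-bis(7,8-dimethoxyquinolin-5-yl)-1-tosylpyrrole
Product: 14 3,4-bis(7,8-dimethoxyquinolin-5-yl)-1H-pyrrole
Conditions: KOH, MeOH/THF, 60 °C
Reagents that add atoms: none
Why: Nucleophilic cleavage of an N-sulfonylpyrrole by hydroxide attack at sulfur with the pyrrolide as leaving group, under which quinolines and aryl methyl ethers are inert.

Step 10
Reactants: 15 (R)-3-bromo-2-methylpropan-1-ol; 16 1-bromo-6-chlorohexane (2.3 equiv)
Product: 18 (S)-9-chloro-2-methylnonan-1-ol, via (6-chlorohexyl)magnesium bromide 17 (not isolated)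
Conditions: 16, Mg, THF, 40 °C; then 15, Li2CuCl4 (3 mol%), THF, −20 °C to rt; aq. NH4Cl
Reagents that add atoms: none
Why: Copper-catalysed alkyl–alkyl Grignard cross-coupling (Kochi coupling), in which the first equivalent of 17 only deprotonates the alcohol, the second displaces the primary bromide, the alkyl chloride is inert, and the stereocentre is a spectator whose descriptor changes from R to S through the priority rules alone.

Step 11
Reactants: 18 (S)-9-chloro-2-methylnonan-1-ol; 19 tert-butyl N-(2-nitrophenylsulfonyl)carbamate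
Product: 21 N-[(2S)-9-chloro-2-methylnonyl]-2-nitrobenzenesulfonamide, via N-Boc sulfonamide 20 (not isolated)
Conditions: PPh3, DIAD, THF, 0 °C to rt; concentrate; TFA, CH2Cl2, rt
Reagents that add atoms: none
Why: Fukuyama–Mitsunobu N-alkylation of the acidic N-Boc sulfonamide at the primary carbinol, followed by acidolysis of the tert-butoxycarbonyl group, neither of which involves the stereocentre β to the reacting carbon.

Step 12
Reactants: 21 N-[(2S)-9-chloro-2-methylnonyl]-2-nitrobenzenesulfonamide
Product: 23 (3S)-3-methyl-1-(2-nitrophenylsulfonyl)azecane, via iodide 22 (not isolated)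
Conditions: NaI, acetone, reflux; filter, concentrate; slow addition to Cs2CO3, MeCN, 60 °C (final 0.005 M)
Reagents that add atoms: none
Why: Finkelstein exchange followed by ring-closing N-alkylation of the 2-nitrobenzenesulfonamide anion (the Fukuyama amine synthesis in its intramolecular form), a method established for eight- to ten-membered cyclic amines, with pseudo-high dilution to suppress dimer formation.

Step 13
Reactants: 23 (3S)-3-methyl-1-(2-nitrophenylsulfonyl)azecane
Product: 24 (S)-3-methylazecane
Conditions: PhSH, K2CO3, MeCN, 50 °C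
Reagents that add atoms: none
Why: Fukuyama denosylation, in which thiolate adds to the nitroarene (SNAr through a Meisenheimer adduct) and the sulfonamide collapses with loss of sulfur dioxide to free the secondary amine.

Step 14
Reactants: 24 (S)-3-methylazecane; 25 1-bromo-3-chloropropane (3 equiv)
Product: 26 (S)-1-(3-chloropropyl)-3-methylazecane
Conditions: K2CO3, acetone, rt; free base used promptly
Reagents that add atoms: none
Why: SN2 N-alkylation that is chemoselective for the C–Br end of the bromochloride, with excess dihalide suppressing double amination.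

Step 15
Reactants: 14 3,4-bis(7,8-dimethoxyquinolin-5-yl)-1H-pyrrole; 26 (S)-1-(3-chloropropyl)-3-methylazecane
Product: 27 (3S)-1-{3-[3,4-bis(7,8-dimethoxyquinolin-5-yl)pyrrol-1-yl]propyl}-3-methylazecane
Conditions: NaH, DMF, 0 °C; then 26, NaI (cat.), 60 °C
Reagents that add atoms: none
Why: N-alkylation of the sodium pyrrolide by SN2 (possibly through the azetidinium ion formed from 26), the pyrrolide being far more nucleophilic than the hindered quinoline nitrogens.

Step 16
Reactants: 27 (3S)-1-{3-[3,4-bis(7,8-dimethoxyquinolin-5-yl)pyrrol-1-yl]propyl}-3-methylazecane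
Product: 28 5,5'-{1-[3-((3S)-3-methylazecan-1-yl)propyl]pyrrole-3,4-diyl}bis(quinoline-7,8-diol), CNP0141397.1
Conditions: BBr3 (12 equiv), CH2Cl2, −78 °C to rt; MeOH; aq. NaHCO3 to pH 7 under argon
Reagents that add atoms: none
Why: Lewis-acid cleavage of the four aryl methyl ethers (bromide attack on the O-methyl of each boron-complexed ether), with excess reagent to saturate the three basic nitrogens and no effect on the remote stereocentre.

**Compound list**

1 | 4-bromo-2-methoxyphenol | COc1cc(Br)ccc1O | starting material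
2 | 4-bromo-2-methoxy-6-nitrophenol | COc1cc(Br)cc([N+](=O)[O-])c1O | intermediate
3 | 5-bromo-1,2-dimethoxy-3-nitrobenzene | COc1cc(Br)cc([N+](=O)[O-])c1OC | intermediate
4 | 2-(3,4-dimethoxy-5-nitrophenyl)-4,4,5,5-tetramethyl-1,3,2-dioxaborolane | COc1cc(B2OC(C)(C)C(C)(C)O2)cc([N+](=O)[O-])c1OC | intermediate
5 | 1-(triisopropylsilyl)pyrrole | CC(C)[Si](C(C)C)(C(C)C)n1cccc1 | starting material
6 | 3,4-dibromo-1-(triisopropylsilyl)pyrrole | CC(C)[Si](C(C)C)(C(C)C)n1cc(Br)c(Br)c1 | intermediate
7 | 3,4-dibromo-1H-pyrrole | Brc1c[nH]cc1Br | intermediate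
8 | 3,4-dibromo-1-tosylpyrrole | Cc1ccc(cc1)S(=O)(=O)n1cc(Br)c(Br)c1 | intermediate
9 | 3,4-bis(3,4-dimethoxy-5-nitrophenyl)-1-tosylpyrrole | Cc1ccc(cc1)S(=O)(=O)n1cc(-c2cc(OC)c(OC)c([N+](=O)[O-])c2)c(-c2cc(OC)c(OC)c([N+](=O)[O-])c2)c1 | intermediate
10 | 3,4-bis(3-amino-4,5-dimethoxyphenyl)-1-tosylpyrrole | Cc1ccc(cc1)S(=O)(=O)n1cc(-c2cc(N)c(OC)c(OC)c2)c(-c2cc(N)c(OC)c(OC)c2)c1 | intermediate
11 | acrolein | C=CC=O | starting material
12 | 3,4-bis(7,8-dimethoxy-1,2-dihydroquinolin-5-yl)-1-tosylpyrrole | Cc1ccc(cc1)S(=O)(=O)n1cc(-c2cc(OC)c(OC)c3NCC=Cc23)c(-c2cc(OC)c(OC)c3NCC=Cc23)c1 | intermediate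
13 | 3,4-bis(7,8-dimethoxyquinolin-5-yl)-1-tosylpyrrole | Cc1ccc(cc1)S(=O)(=O)n1cc(-c2cc(OC)c(OC)c3ncccc23)c(-c2cc(OC)c(OC)c3ncccc23)c1 | intermediate
14 | 3,4-bis(7,8-dimethoxyquinolin-5-yl)-1H-pyrrole | COc1cc(-c2c[nH]cc2-c2cc(OC)c(OC)c3ncccc23)c2cccnc2c1OC | intermediate
15 | (R)-3-bromo-2-methylpropan-1-ol | C[C@H](CO)CBr | starting material
16 | 1-bromo-6-chlorohexane | ClCCCCCCBr | starting material
17 | (6-chlorohexyl)magnesium bromide | ClCCCCCC[Mg]Br | intermediate
18 | (S)-9-chloro-2-methylnonan-1-ol | C[C@H](CO)CCCCCCCCl | intermediate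
19 | tert-butyl N-(2-nitrophenylsulfonyl)carbamate | CC(C)(C)OC(=O)NS(=O)(=O)c1ccccc1[N+](=O)[O-] | starting material
20 | tert-butyl N-[(2S)-9-chloro-2-methylnonyl]-N-(2-nitrophenylsulfonyl)carbamate | C[C@H](CN(C(=O)OC(C)(C)C)S(=O)(=O)c1ccccc1[N+](=O)[O-])CCCCCCCCl | intermediate
21 | N-[(2S)-9-chloro-2-methylnonyl]-2-nitrobenzenesulfonamide | C[C@H](CNS(=O)(=O)c1ccccc1[N+](=O)[O-])CCCCCCCCl | intermediate
22 | N-[(2S)-9-iodo-2-methylnonyl]-2-nitrobenzenesulfonamide | C[C@H](CNS(=O)(=O)c1ccccc1[N+](=O)[O-])CCCCCCCI | intermediate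
23 | (3S)-3-methyl-1-(2-nitrophenylsulfonyl)azecane | C[C@H]1CCCCCCCN(S(=O)(=O)c2ccccc2[N+](=O)[O-])C1 | intermediate
24 | (S)-3-methylazecane | C[C@H]1CCCCCCCNC1 | intermediate
25 | 1-bromo-3-chloropropane | ClCCCBr | starting material
26 | (S)-1-(3-chloropropyl)-3-methylazecane | C[C@H]1CCCCCCCN(CCCCl)C1 | intermediate
27 | (3S)-1-{3-[3,4-bis(7,8-dimethoxyquinolin-5-yl)pyrrol-1-yl]propyl}-3-methylazecane | C[C@H]1CCCCCCCN(CCCn2cc(-c3cc(OC)c(OC)c4ncccc34)c(-c3cc(OC)c(OC)c4ncccc34)c2)C1 | intermediate
28 | 5,5'-{1-[3-((3S)-3-methylazecan-1-yl)propyl]pyrrole-3,4-diyl}bis(quinoline-7,8-diol) | C[C@H]1CCCCCCCN(CCCn2cc(-c3cc(O)c(O)c4ncccc34)c(-c3cc(O)c(O)c4ncccc34)c2)C1 | target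

**Step count**

Total: 16 steps. Longest linear sequence: 9 steps (steps 1, 2, 3, 6, 7, 8, 9, 15, 16).

**Steps most likely to fail**

1. Step 8. Acrolein may oligomerise faster than it annulates, the second arm may stop at the mono-quinoline, or acid may loosen the sulfonyl group and expose the pyrrole to alkylation. The fallback sets out from 3 and comes back at 13, moving the annulation to a simple mono-aniline. Reduction of the nitro group of 3 with Fe and NH4Cl in EtOH/H2O at 80 °C, which keeps the C–Br bond, should give 5-bromo-2,3-dimethoxyaniline F1. A single Skraup annulation of F1 with 11 under the conditions of step 8 should give 5-bromo-7,8-dimethoxyquinoline F2, closing at the only open ortho carbon. Miyaura borylation (B2pin2, Pd(dppf)Cl2, KOAc, dioxane, 90 °C) should give 7,8-dimethoxy-5-(4,4,5,5-tetramethyl-1,3,2-dioxaborolan-2-yl)quinoline F3. Twofold Suzuki–Miyaura coupling of F3 with 8 (Pd(PPh3)4, Na2CO3, DME/H2O, 85 °C) rejoins the route at 13.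

2. Step 12. Intermolecular N-alkylation, leading to dimers and oligomers, may outrun the entropically and transannularly disfavoured ten-membered closure. The fallback sets out from 15 and comes back at 23, closing the ring at a C=C bond instead. Copper-catalysed coupling of 15 with but-3-enylmagnesium bromide (Li2CuCl4, THF) should give (S)-2-methylhept-6-en-1-ol F4. Mitsunobu coupling of F4 (PPh3, DIAD, THF) with N-(but-3-enyl)-2-nitrobenzenesulfonamide F5, itself made from but-3-en-1-amine and 2-nitrobenzenesulfonyl chloride with Et3N, should give N-(but-3-enyl)-N-[(2S)-2-methylhept-6-enyl]-2-nitrobenzenesulfonamide F6. Ring-closing metathesis with the second-generation Grubbs catalyst in toluene at 80 °C and 0.002 M should give (3S)-3-methyl-1-(2-nitrophenylsulfonyl)-1,2,3,4,5,6,9,10-octahydroazecine F7 as an alkene mixture. Diimide reduction (TsNHNH2, NaOAc, DME/H2O, reflux), which spares the nitro group, returns to 23.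

3. Step 16. Ether cleavage may stall because the Lewis acid is sequestered by the three basic nitrogens, and the liberated catechols may oxidise during the neutralisation needed to free the amine. The fallback sets out from 13 and comes back at 28, moving the demethylation to a robust intermediate and ending with a mild acidolysis. BBr3 in CH2Cl2 on 13 should give 3,4-bis(7,8-dihydroxyquinolin-5-yl)-1-tosylpyrrole F8. Treatment with NaH and MOMCl in DMF at 0 °C should give 3,4-bis[7,8-bis(methoxymethoxy)quinolin-5-yl]-1-tosylpyrrole F9. KOH in MeOH/THF should give 3,4-bis[7,8-bis(methoxymethoxy)quinolin-5-yl]-1H-pyrrole F10. Alkylation with 26 as in step 15 should give (3S)-1-{3-[3,4-bis(7,8-bis(methoxymethoxy)quinolin-5-yl)pyrrol-1-yl]propyl}-3-methylazecane F11. HCl in MeOH at 40 °C, followed by neutralisation under argon, should release 28 without Lewis acid.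

**Further compounds**

F1 | step 8 | 5-bromo-2,3-dimethoxyaniline | COc1cc(Br)cc(N)c1OC
F2 | step 8 | 5-bromo-7,8-dimethoxyquinoline | COc1cc(Br)c2cccnc2c1OC
F3 | step 8 | 7,8-dimethoxy-5-(4,4,5,5-tetramethyl-1,3,2-dioxaborolan-2-yl)quinoline | COc1cc(B2OC(C)(C)C(C)(C)O2)c2cccnc2c1OC
F4 | step 12 | (S)-2-methylhept-6-en-1-ol | C[C@H](CO)CCCC=C
F5 | step 12 | N-(but-3-enyl)-2-nitrobenzenesulfonamide | C=CCCNS(=O)(=O)c1ccccc1[N+](=O)[O-]
F6 | step 12 | N-(but-3-enyl)-N-[(2S)-2-methylhept-6-enyl]-2-nitrobenzenesulfonamide | C[C@H](CN(CCC=C)S(=O)(=O)c1ccccc1[N+](=O)[O-])CCCC=C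
F7 | step 12 | (3S)-3-methyl-1-(2-nitrophenylsulfonyl)-1,2,3,4,5,6,9,10-octahydroazecine | C[C@H]1CCCC=CCCN(S(=O)(=O)c2ccccc2[N+](=O)[O-])C1
F8 | step 16 | 3,4-bis(7,8-dihydroxyquinolin-5-yl)-1-tosylpyrrole | Cc1ccc(cc1)S(=O)(=O)n1cc(-c2cc(O)c(O)c3ncccc23)c(-c2cc(O)c(O)c3ncccc23)c1
F9 | step 16 | 3,4-bis[7,8-bis(methoxymethoxy)quinolin-5-yl]-1-tosylpyrrole | Cc1ccc(cc1)S(=O)(=O)n1cc(-c2cc(OCOC)c(OCOC)c3ncccc23)c(-c2cc(OCOC)c(OCOC)c3ncccc23)c1
F10 | step 16 | 3,4-bis[7,8-bis(methoxymethoxy)quinolin-5-yl]-1H-pyrrole | COCOc1cc(-c2c[nH]cc2-c2cc(OCOC)c(OCOC)c3ncccc23)c2cccnc2c1OCOC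
F11 | step 16 | (3S)-1-{3-[3,4-bis(7,8-bis(methoxymethoxy)quinolin-5-yl)pyrrol-1-yl]propyl}-3-methylazecane | C[C@H]1CCCCCCCN(CCCn2cc(-c3cc(OCOC)c(OCOC)c4ncccc34)c(-c3cc(OCOC)c(OCOC)c4ncccc34)c2)C1
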